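**Retrosynthetic overview**

1. Ring A carries OMe at position 1, OH at position 4, a CH2 at position 5 and O-aryl at position 6; ring B is meta-substituted (O and CH2); ring C has its CH2 para to OH and meta to O-aryl; ring D is para-substituted (O and CH2). The route rests on the CH2–CH2 bond between the benzylic carbon of ring D and the benzylic carbon at position 5 of ring A, which is wedged between the OH-bearing and the O-aryl-bearing carbons. This bond is made last, by loss of SO2 from a 19-membered dibenzylic sulfone (19 → 18 ring contraction); only BCl3 removal of two isopropyl ethers follows.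
2. The sulfone comes from the thioether, closed by double SN2 of sulfide on the ring A/ring D bis(benzylic bromide); the dibromide comes from the diol and the diol from a seco dialdehyde.
3. Seco dialdehyde: ring D is attached by SNAr of the ring C phenol on 4-fluorobenzaldehyde; the ring A formyl group comes from lithiation between the two flanking ring A oxygens and DMF.
4. The CH2CH2 bridge between rings B and C comes from hydroboration of a ring C styrene (from 3,4-dihydroxybenzaldehyde) and B-alkyl Suzuki coupling with the A–B aryl bromide (from isovanillin by Ullmann ether synthesis, Dakin-type oxidation and O-isopropylation).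
5. Ring order: the four benzene rings are bought; the macrocycle is the only ring made, closed as the 19-membered thia ring (step 11) and contracted to the 18-membered ring (step 13).

Key step: step 13

Remark: the target has no stereocentre, so no stereocontrol is needed; ring B is brought in as commercial 1-bromo-3-iodobenzene because the bridge between rings B and C is made by a Suzuki coupling.

**Route**

Step 1
Reactants: 1 isovanillin (3-hydroxy-4-methoxybenzaldehyde); 2 1-bromo-3-iodobenzene
Product: 3 3-(3-bromophenoxy)-4-methoxybenzaldehyde
Conditions: CuI (10 mol%), N,N-dimethylglycine hydrochloride (30 mol%), Cs2CO3, 1,4-dioxane, 90 °C; 2 in excess (1.5 equiv)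
Reagents that add atoms: none
Why: Ullmann-type diaryl ether synthesis, in which the copper catalyst activates the C–I bond much faster than the C–Br bond at 90 °C, so the phenoxide of 1 should replace iodide only, and the excess of 2 suppresses a second coupling.

Step 2
Reactants: 3 3-(3-bromophenoxy)-4-methoxybenzaldehyde
Product: 5 3-(3-bromophenoxy)-4-methoxyphenol, via aryl formate 4 (not isolated)
Conditions: mCPBA, CH2Cl2, 0 °C → rt; then K2CO3 (cat.), MeOH, rt
Reagents that add atoms: mCPBA (3-chloroperoxybenzoic acid), SMILES OOC(=O)c1cccc(Cl)c1
Why: Baeyer–Villiger (Dakin-type) oxidation, in which the electron-rich aryl group para to OMe migrates in the Criegee intermediate to give the aryl formate, which mild methanolysis cleaves to the phenol while the aryl bromide and diaryl ether are inert.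

Step 3
Reactants: 5 3-(3-bromophenoxy)-4-methoxyphenol
Product: 6 2-(3-bromophenoxy)-1-methoxy-4-(propan-2-yloxy)benzene
Conditions: 2-bromopropane, K2CO3, DMF, 60 °C
Reagents that add atoms: 2-bromopropane, SMILES CC(C)Br
Why: Williamson ether synthesis on the phenoxide; the isopropyl ether is chosen because it should survive organolithium, light and radicals and is cleaved later by BCl3 beside a methyl ether.

Step 4
Reactants: 7 3,4-dihydroxybenzaldehyde
Product: 8 3-hydroxy-4-(propan-2-yloxy)benzaldehyde
Conditions: 2-bromopropane (1.1 equiv), K2CO3 (1.0 equiv), DMF, rt → 40 °C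
Reagents that add atoms: 2-bromopropane, SMILES CC(C)Br
Why: Regioselective Williamson alkylation, since the 4-OH conjugated to the formyl group is the more acidic phenol, so one equivalent of base gives the 4-phenoxide and hence the 4-ether.

Step 5
Reactants: 8 3-hydroxy-4-(propan-2-yloxy)benzaldehyde
Product: 9 5-ethenyl-2-(propan-2-yloxy)phenol
Conditions: Ph3PCH3Br (2.5 equiv), KOtBu (2.5 equiv), THF, 0 °C → rt; product kept cold and used promptly
Reagents that add atoms: methyltriphenylphosphonium bromide, SMILES C[P+](c1ccccc1)(c1ccccc1)c1ccccc1.[Br-]
Why: Wittig methylenation, in which one extra equivalent of ylide is spent on the phenol, whose phenoxide is meta to the formyl group and so does not deactivate it.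

Step 6
Reactants: 9 5-ethenyl-2-(propan-2-yloxy)phenol; 6 2-(3-bromophenoxy)-1-methoxy-4-(propan-2-yloxy)benzene
Product: 11 5-[2-[3-[2-methoxy-5-(propan-2-yloxy)phenoxy]phenyl]ethyl]-2-(propan-2-yloxy)phenol, via alkylborane 10 (not isolated)
Conditions: 9-BBN (2.3 equiv), THF, 0 °C → rt; then 6, PdCl2(dppf) (5 mol%), aq. K3PO4, THF/DMF, 65 °C
Reagents that add atoms: none
Why: Anti-Markovnikov hydroboration of the styrene with 9-BBN (one equivalent of borane is taken up by the phenol as a borinate that the aqueous base hydrolyses) followed by B-alkyl Suzuki–Miyaura coupling with the aryl bromide, which should give the CH2CH2 bridge between rings B and C directly with no alkene left to reduce.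

Step 7
Reactants: 11 5-[2-[3-[2-methoxy-5-(propan-2-yloxy)phenoxy]phenyl]ethyl]-2-(propan-2-yloxy)phenol
Product: 13 2-[3-[2-[3-hydroxy-4-(propan-2-yloxy)phenyl]ethyl]phenoxy]-3-methoxy-6-(propan-2-yloxy)benzaldehyde, via dilithio species 12 (not isolated)
Conditions: n-BuLi (2.4 equiv), TMEDA, THF, 0 °C; DMF, 0 °C → rt; aq. NH4Cl
Reagents that add atoms: N,N-dimethylformamide, SMILES CN(C)C=O
Why: Directed ortho-metalation, in which the phenol is deprotonated first (deactivating ring C) and the ring A hydrogen at position 5, the only one flanked by two ether oxygens, should then be removed selectively as in 1,2,4-trialkoxybenzenes, before DMF formylates the aryllithium.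

Step 8
Reactants: 13 2-[3-[2-[3-hydroxy-4-(propan-2-yloxy)phenyl]ethyl]phenoxy]-3-methoxy-6-(propan-2-yloxy)benzaldehyde; 14 4-fluorobenzaldehyde
Product: 15 2-[3-[2-[3-(4-formylphenoxy)-4-(propan-2-yloxy)phenyl]ethyl]phenoxy]-3-methoxy-6-(propan-2-yloxy)benzaldehyde (seco dialdehyde)
Conditions: K2CO3, DMF, 120 °C
Reagents that add atoms: none
Why: SNAr by addition–elimination, in which the ring C phenoxide adds para to the formyl group of 14 and fluoride leaves from the Meisenheimer intermediate, while the hindered ring A aldehyde is a spectator.

Step 9
Reactants: 15 seco dialdehyde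
Product: 16 [2-[3-[2-[3-[4-(hydroxymethyl)phenoxy]-4-(propan-2-yloxy)phenyl]ethyl]phenoxy]-3-methoxy-6-(propan-2-yloxy)phenyl]methanol (seco diol)
Conditions: NaBH4, MeOH/THF, 0 °C
Reagents that add atoms: none
Why: Hydride reduction of both aryl aldehydes by NaBH4, which leaves the ethers untouched.

Step 10
Reactants: 16 seco diol
Product: 17 seco dibromide (ring A CH2Br, ring D CH2Br)
Conditions: PBr3, CH2Cl2, 0 °C; crude product used at once
Reagents that add atoms: phosphorus tribromide, SMILES BrP(Br)Br
Why: Conversion of the benzylic alcohols into bromides through phosphite esters and SN2 attack of bromide, run cold and without storage because the 2,6-dioxygenated benzylic bromide on ring A ionises easily.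

Step 11
Reactants: 17 seco dibromide
Product: 18 19-membered macrocyclic dibenzylic thioether (ring A–CH2–S–CH2–ring D)
Conditions: Na2S·9H2O (1.2 equiv), DMF, rt, syringe-pump addition of 17 (final concentration ca. 2 mM)
Reagents that add atoms: Na2S (sodium sulfide), SMILES [Na+].[Na+].[S-2]
Why: Double SN2 thioether macrocyclisation, in which sulfide displaces one benzylic bromide and the resulting thiolate closes the 19-membered ring on the other, with high dilution favouring ring closure over chain growth.

Step 12
Reactants: 18 macrocyclic thioether
Product: 19 19-membered macrocyclic dibenzylic sulfone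
Conditions: mCPBA (2.2 equiv), CH2Cl2, 0 °C → rt
Reagents that add atoms: mCPBA (3-chloroperoxybenzoic acid), SMILES OOC(=O)c1cccc(Cl)c1
Why: Peracid oxidation of the sulfide through the sulfoxide to the sulfone, at a temperature where the electron-rich arenes and ethers should not be attacked.

Step 13
Reactants: 19 macrocyclic dibenzylic sulfone
Product: 20 diisopropyl ether of the target macrocycle (18-membered ring)
Conditions: hν (254 nm, quartz), degassed benzene (ca. 1 mM), rt
Reagents that add atoms: none
Why: Excitation homolyses one benzylic C–S bond, the benzylsulfonyl radical loses SO2, and the two benzylic radicals on the ring A and ring D carbons, still joined through rings A–B–C–D, recombine to the CH2–CH2 bridge. The closest known reaction type is the photochemical (or pyrolytic) SO2 extrusion from dibenzylic sulfones that makes the ethano bridges of cyclophanes. The 18-membered ring is closed by intramolecular radical–radical recombination of a tethered 1,18-biradical, that is, by contraction of the 19-membered sulfone ring by one atom. No stereocentre is formed. The step needs recombination to win over intermolecular coupling, hydrogen abstraction and cleavage of other bonds: the tether holds the radical pair together at millimolar dilution, degassed benzene is a poor hydrogen donor, benzyl radicals have no β-hydrogen for disproportionation, the isopropyl ethers offer no benzylic C–O bond, and the nearly barrierless recombination should tolerate the two ortho oxygen substituents beside the ring A benzylic carbon.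

Step 14
Reactants: 20 diisopropyl ether of the target macrocycle
Product: 21 target CNP0179896.0
Conditions: BCl3, CH2Cl2, −78 → 0 °C; then MeOH/H2O
Reagents that add atoms: none
Why: Lewis-acid ether dealkylation, in which BCl3 complexes the ether oxygens and the secondary isopropyl group leaves as 2-chloropropane far faster than a methyl group, so both phenols should be freed while the ring A methyl ether is kept.

**Compound list**

1 | isovanillin (3-hydroxy-4-methoxybenzaldehyde) | COc1ccc(C=O)cc1O | starting material
2 | 1-bromo-3-iodobenzene | Brc1cccc(I)c1 | starting material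
3 | 3-(3-bromophenoxy)-4-methoxybenzaldehyde | COc1ccc(C=O)cc1Oc1cccc(Br)c1 | intermediate
4 | 3-(3-bromophenoxy)-4-methoxyphenyl formate (not isolated) | COc1ccc(OC=O)cc1Oc1cccc(Br)c1 | intermediate
5 | 3-(3-bromophenoxy)-4-methoxyphenol | COc1ccc(O)cc1Oc1cccc(Br)c1 | intermediate
6 | 2-(3-bromophenoxy)-1-methoxy-4-(propan-2-yloxy)benzene | COc1ccc(OC(C)C)cc1Oc1cccc(Br)c1 | intermediate
7 | 3,4-dihydroxybenzaldehyde | O=Cc1ccc(O)c(O)c1 | starting material
8 | 3-hydroxy-4-(propan-2-yloxy)benzaldehyde | CC(C)Oc1ccc(C=O)cc1O | intermediate
9 | 5-ethenyl-2-(propan-2-yloxy)phenol | C=Cc1ccc(OC(C)C)c(O)c1 | intermediate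
10 | B-alkyl-9-BBN adduct of 9 with the phenol held as its 9-BBN borinate (not isolated) | CC(C)Oc1ccc(CCB2C3CCCC2CCC3)cc1OB1C2CCCC1CCC2 | intermediate
11 | 5-[2-[3-[2-methoxy-5-(propan-2-yloxy)phenoxy]phenyl]ethyl]-2-(propan-2-yloxy)phenol | COc1ccc(OC(C)C)cc1Oc1cccc(CCc2ccc(OC(C)C)c(O)c2)c1 | intermediate
12 | lithium phenoxide of 11 lithiated at position 5 of ring A (not isolated) | COc1ccc(OC(C)C)c([Li])c1Oc1cccc(CCc2ccc(OC(C)C)c(O[Li])c2)c1 | intermediate
13 | 2-[3-[2-[3-hydroxy-4-(propan-2-yloxy)phenyl]ethyl]phenoxy]-3-methoxy-6-(propan-2-yloxy)benzaldehyde | COc1ccc(OC(C)C)c(C=O)c1Oc1cccc(CCc2ccc(OC(C)C)c(O)c2)c1 | intermediate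
14 | 4-fluorobenzaldehyde | O=Cc1ccc(F)cc1 | starting material
15 | seco dialdehyde (ring A CHO, ring D CHO) | COc1ccc(OC(C)C)c(C=O)c1Oc1cccc(CCc2ccc(OC(C)C)c(Oc3ccc(C=O)cc3)c2)c1 | intermediate
16 | seco diol (ring A CH2OH, ring D CH2OH) | COc1ccc(OC(C)C)c(CO)c1Oc1cccc(CCc2ccc(OC(C)C)c(Oc3ccc(CO)cc3)c2)c1 | intermediate
17 | seco dibromide (ring A CH2Br, ring D CH2Br) | COc1ccc(OC(C)C)c(CBr)c1Oc1cccc(CCc2ccc(OC(C)C)c(Oc3ccc(CBr)cc3)c2)c1 | intermediate
18 | 19-membered macrocyclic dibenzylic thioether | COc1ccc(OC(C)C)c2c1Oc1cccc(c1)CCc1ccc(OC(C)C)c(c1)Oc1ccc(cc1)CSC2 | intermediate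
19 | 19-membered macrocyclic dibenzylic sulfone | COc1ccc(OC(C)C)c2c1Oc1cccc(c1)CCc1ccc(OC(C)C)c(c1)Oc1ccc(cc1)CS(=O)(=O)C2 | intermediate
20 | diisopropyl ether of the target macrocycle | COc1ccc(OC(C)C)c2c1Oc1cccc(c1)CCc1ccc(OC(C)C)c(c1)Oc1ccc(cc1)CC2 | intermediate
21 | CNP0179896.0 | COc1ccc(O)c2c1Oc1cccc(c1)CCc1ccc(O)c(c1)Oc1ccc(cc1)CC2 | target

**Step count and risks**

Total step count: 14. Longest linear sequence: 12 steps (steps 1, 2, 3 and 6–14, from isovanillin).

Steps most likely to fail:

1. Step 13 (SO2 extrusion). The excited diaryl ether units may rearrange by aryl migration, the benzylic radical pair may couple through a ring position or abstract hydrogen before its ends meet, and the product absorbs the same light, so over-irradiation could degrade it. The fallback sets out from sulfone 19 and comes back at 20. A Ramberg–Bäcklund reaction of 19 (KOH on Al2O3, CBr2F2, t-BuOH/CH2Cl2, rt) proceeds by α-bromination, 1,3-elimination to the episulfone and loss of SO2. It should give the macrocyclic stilbene with a CH=CH bridge between rings D and A F1 (drawn as the Z isomer; either isomer serves). Hydrogenation of the alkene (H2, Pd/C, EtOAc) should then give 20.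

2. Step 11 (thioether macrocyclisation). Intermolecular sulfide bridging may give oligomers, and the activated benzylic bromide on ring A may be lost by solvolysis before sulfur is attached. The fallback sets out from dibromide 17 and comes back at 18. KSAc in DMF at 0 °C should convert both bromides quickly under neutral conditions into the seco bis(thioacetate) F2. Methanolysis (K2CO3, degassed MeOH) should free the seco dithiol F3. Oxidation at high dilution (I2, Et3N, CH2Cl2/MeOH) should close the 20-membered cyclic disulfide F4, a reversible ring closure that can correct oligomers by disulfide exchange. Desulfurisation with P(NEt2)3 in benzene (attack of phosphorus on sulfur, then SN2 of the thiolate at a benzylic carbon) should contract F4 to thioether 18.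

3. Step 7 (ortho-metalation and formylation). The lithium phenoxide may aggregate the base, so that metalation stalls. Under the more forcing conditions then needed it may spread to positions next to only one ether oxygen on ring A or B, or to a benzylic CH2. The fallback sets out from phenol 11 and comes back at 15. Silylation (TIPSCl, imidazole, DMF) should give the triisopropylsilyl ether F5, which needs only one equivalent of base, stays in solution and shields ring C. Lithiation between the two flanking oxygens of ring A (n-BuLi, TMEDA, THF, 0 °C) and DMF should give the silyl-protected ring A aldehyde F6. Treating F6 with 4-fluorobenzaldehyde 14 and CsF in DMF at 80 °C should unmask the phenoxide in the flask and carry out the SNAr, giving dialdehyde 15 directly.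

**Further compounds**

F1 | step 13 | macrocyclic Z-stilbene with a CH=CH bridge between rings D and A, diisopropyl ether | COc1ccc(OC(C)C)c2c1Oc1cccc(c1)CCc1ccc(OC(C)C)c(c1)Oc1ccc(cc1)/C=C\2
F2 | step 11 | seco bis(thioacetate) (ring A CH2SAc, ring D CH2SAc) | COc1ccc(OC(C)C)c(CSC(C)=O)c1Oc1cccc(CCc2ccc(OC(C)C)c(Oc3ccc(CSC(C)=O)cc3)c2)c1
F3 | step 11 | seco dithiol (ring A CH2SH, ring D CH2SH) | COc1ccc(OC(C)C)c(CS)c1Oc1cccc(CCc2ccc(OC(C)C)c(Oc3ccc(CS)cc3)c2)c1
F4 | step 11 | 20-membered macrocyclic dibenzylic disulfide | COc1ccc(OC(C)C)c2c1Oc1cccc(c1)CCc1ccc(OC(C)C)c(c1)Oc1ccc(cc1)CSSC2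
F5 | step 7 | triisopropylsilyl ether of phenol 11 | COc1ccc(OC(C)C)cc1Oc1cccc(CCc2ccc(OC(C)C)c(O[Si](C(C)C)(C(C)C)C(C)C)c2)c1
F6 | step 7 | triisopropylsilyl ether of aldehyde 13 | COc1ccc(OC(C)C)c(C=O)c1Oc1cccc(CCc2ccc(OC(C)C)c(O[Si](C(C)C)(C(C)C)C(C)C)c2)c1
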